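**Plan**
- Numbering follows the cembranes: C1 is the ring methine bonded to the gem-dimethyl carbon C15, C3 carries the acetate, C4 is the methyl-bearing ether carbon, C7 is the carbinol, C8 carries the exocyclic methylene C19, and C11=C12 is the E alkene. The 14-membered carbocycle C1–C14 is bridged by the oxane O–C15–C1–C2–C3–C4. The feature exploited is the exomethylene carbon C8 next to the C7 carbinol (a masked 2-bromoallyl silyl ether) together with the C9–C10 ethano unit homoallylic to C11=C12 (a masked terminal 1,3-diene).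
- Retrosynthesis: cut the C7 O–Si bond, then C8–C9 (the carbocycle), then C9=C10 and C11=C12 (olefinations), C7–C8 (acylation), O–C15 (oxane), O–C4 (epoxide opening), C5–C6 (Claisen) and C3–C4 (isopropenyl addition). This leads back to the keto aldehyde from (R)-limonene oxide.
- Forward: both arms are grown linearly on the limonene-derived C1 centre. The oxane is closed in step 8 (O4 onto C15) and the 14-membered ring last, in step 16 (C8–C9).
- Stereochemistry: C1 (R) comes from (R)-limonene. C3 (R) and C4 (S) come from Shi epoxidation of the 3E alkene followed by invertive lactonisation at C4. C7 (R) comes from CBS reduction of the α-bromo enone. 11E comes from the Horner–Wadsworth–Emmons step.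

Key step: step 16

Remark: commercial (+)-limonene 1,2-oxide (cis/trans mixture made from (R)-limonene) is used as such, because step 1 destroys both epoxide centres. Locants in the step texts are cembrane locants.

**Step 1**
Reactants: 1 (+)-limonene 1,2-oxide
Product: 3 (3R)-6-oxo-3-(prop-1-en-2-yl)heptanal, via limonene-1,2-diol 2 (not isolated)
Conditions: H5IO6, THF/H2O, 0 °C to rt
Reagents that add atoms: water, O
Why: Periodic acid hydrolyses the epoxide to the 1,2-diol and cleaves it (Malaprade glycol cleavage), so both epoxide diastereomers converge on one keto aldehyde and the isopropenyl-bearing centre (future C1) is untouched.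

**Step 2**
Reactants: 3 (3R)-6-oxo-3-(prop-1-en-2-yl)heptanal; 4 2-bromopropene
Product: 5 (5R)-7-hydroxy-8-methyl-5-(prop-1-en-2-yl)non-8-en-2-one (both C7 epimers)
Conditions: CrCl2, NiCl2 (cat.), DMF, rt
Reagents that add atoms: 4 2-bromopropene, CC(Br)=C
Why: Nozaki–Hiyama–Kishi alkenylation adds the isopropenylchromium(III) species to the aldehyde and ignores the methyl ketone, forming C3–C4; the new carbinol arises as both epimers, which does not matter because C3 becomes sp2 in step 3.

**Step 3**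
Reactants: 5 allylic alcohol; 6 triethyl orthoacetate
Product: 8 ethyl (4E,7R)-4-methyl-10-oxo-7-(prop-1-en-2-yl)undec-4-enoate, via ketene acetal 7 (not isolated)
Conditions: MeC(OEt)3 (neat), EtCO2H (cat.), 140 °C, EtOH distilled off
Reagents that add atoms: 6 triethyl orthoacetate, CC(OCC)(OCC)OCC
Why: Johnson–Claisen rearrangement of the mixed ketene acetal through a chair with the C2 substituent equatorial forms C5–C6, delivers C7 as an ester and gives the trisubstituted C3=C4 alkene as the E isomer.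

**Step 4**
Reactants: 8 keto ester; 9 tert-butyl diethylphosphonoacetate
Product: 10 1-tert-butyl 12-ethyl (2E,6R,8E)-3,9-dimethyl-6-(prop-1-en-2-yl)dodeca-2,8-dienedioate
Conditions: NaH, THF, 0 °C to 50 °C (phosphonate anion preformed)
Reagents that add atoms: 9 tert-butyl diethylphosphonoacetate, CCOP(=O)(CC(=O)OC(C)(C)C)OCC
Why: Horner–Wadsworth–Emmons olefination of the methyl ketone should give mainly the 11E enoate (ester trans to the longer chain), with the minor 11Z isomer to be removed by chromatography; the tert-butyl ester is chosen so that this arm stays inert in steps 5–11.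

**Step 5**
Reactants: 10 diester
Product: 12 tert-butyl (2E,6R,8R)-8-hydroxy-3-methyl-8-[(2S)-2-methyl-5-oxooxolan-2-yl]-6-(prop-1-en-2-yl)oct-2-enoate, via (3R,4R)-epoxide 11 (not isolated)
Conditions: Shi ketone (D-fructose-derived, 30 mol%), Oxone, K2CO3, Bu4NHSO4, MeCN–DMM/aq. borate buffer (pH 10.5), 0 °C; then CSA (cat.), wet CH2Cl2, rt
Reagents that add atoms: Oxone (potassium peroxymonosulfate), [K+].[O-]S(=O)(=O)OO; water, O
Why: Shi asymmetric epoxidation attacks the electron-rich trisubstituted 3E alkene (the enoate is inert and the 1,1-disubstituted isopropenyl group is slower) under reagent control to give the (3R,4R)-epoxide, and acid then causes 5-exo opening by the ester carbonyl at the tertiary C4 with inversion (epoxy ester lactonisation), which sets C3 (R) and C4 (S) and forms the C4–O bond with no ring-size ambiguity.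

**Step 6**
Reactants: 12 hydroxy lactone; 13 N,O-dimethylhydroxylamine hydrochloride
Product: 14 tert-butyl (2E,6R,8R,9S)-8,9-dihydroxy-12-[methoxy(methyl)amino]-3,9-dimethyl-12-oxo-6-(prop-1-en-2-yl)dodec-2-enoate
Conditions: i-PrMgCl, THF, −20 to 0 °C; used without storage
Reagents that add atoms: 13 N,O-dimethylhydroxylamine hydrochloride, CNOC.Cl
Why: Weinreb aminolysis of the γ-lactone by the chloromagnesium amide frees the tertiary C4 hydroxyl and leaves C7 as an acyl donor that stops at the ketone stage, while the hindered, conjugated tert-butyl ester does not react.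

**Step 7**
Reactants: 14 diol amide; 15 acetic anhydride
Product: 16 tert-butyl (2E,6R,8R,9S)-8-acetoxy-9-hydroxy-12-[methoxy(methyl)amino]-3,9-dimethyl-12-oxo-6-(prop-1-en-2-yl)dodec-2-enoate
Conditions: pyridine, DMAP (cat.), CH2Cl2, 0 °C
Reagents that add atoms: 15 acetic anhydride, CC(=O)OC(C)=O
Why: Acylation is selective for the secondary C3 hydroxyl over the tertiary C4 hydroxyl, and the acetate blocks the competing five-membered ether closure from O3 in step 8.

**Step 8**
Reactants: 16 hydroxy acetate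
Product: 17 tert-butyl (2E)-5-[(3R,5R,6S)-5-acetoxy-6-{3-[methoxy(methyl)amino]-3-oxopropyl}-2,2,6-trimethyloxan-3-yl]-3-methylpent-2-enoate
Conditions: Co(salen) (cat.), N-fluoro-2,4,6-trimethylpyridinium triflate, PhSiH3, PhCF3, rt; NaHCO3 work-up
Reagents that add atoms: none
Why: Cobalt-catalysed hydrogen-atom-transfer hydroalkoxylation (Mukaiyama-type radical–polar crossover) turns the isopropenyl group into a tertiary C15 cation equivalent that is trapped by the C4 hydroxyl in a Markovnikov 6-exo closure to the oxane; no stereocentre is formed and the β,β-disubstituted enoate is a poor hydrogen-atom acceptor.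

**Step 9**
Reactants: 17 oxane Weinreb amide; 18 1,1-dibromoethene
Product: 19 tert-butyl (2E)-5-[(3R,5R,6S)-5-acetoxy-6-(4-bromo-3-oxopent-4-en-1-yl)-2,2,6-trimethyloxan-3-yl]-3-methylpent-2-enoate
Conditions: 18 (1.3 equiv), n-BuLi (1.2 equiv), THF/Et2O/pentane 4:1:1, −110 °C; then 17, −105 °C; aq. NH4Cl
Reagents that add atoms: 18 1,1-dibromoethene, C=C(Br)Br
Why: Weinreb ketone synthesis with 1-bromo-1-lithioethene (from Br/Li exchange) gives the α-bromo enone when the chelated tetrahedral adduct collapses on work-up, and at this temperature the acetate and the tert-butyl enoate should react far more slowly than the chelating amide.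

**Step 10**
Reactants: 19 α-bromo enone
Product: 20 tert-butyl (2E)-5-[(3R,5R,6S)-5-acetoxy-6-[(3R)-4-bromo-3-hydroxypent-4-en-1-yl]-2,2,6-trimethyloxan-3-yl]-3-methylpent-2-enoate
Conditions: (S)-Me-CBS oxazaborolidine, catecholborane, toluene, −78 °C
Reagents that add atoms: none
Why: Corey–Bakshi–Shibata reduction under reagent control, with the 1-bromovinyl group acting as the large substituent, should deliver the (7R) alcohol from the (S)-catalyst by the standard model; the bromine is what makes this vinyl ketone a well-differentiated substrate.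

**Step 11**
Reactants: 20 bromoallylic alcohol; 21 tert-butyldimethylsilyl triflate
Product: 22 tert-butyl (2E)-5-[(3R,5R,6S)-5-acetoxy-6-{(3R)-4-bromo-3-[(tert-butyldimethylsilyl)oxy]pent-4-en-1-yl}-2,2,6-trimethyloxan-3-yl]-3-methylpent-2-enoate
Conditions: 2,6-lutidine, CH2Cl2, −78 °C
Reagents that add atoms: 21 tert-butyldimethylsilyl triflate, CC(C)(C)[Si](C)(C)OS(=O)(=O)C(F)(F)F
Why: Silylation of the only free hydroxyl protects C7 with a group that survives hydride, ylide and aqueous carbonate and can be removed at the end without touching the acetate.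

**Step 12**
Reactants: 22 silyl ether
Product: 23 (2E)-5-[(3R,5R,6S)-6-{(3R)-4-bromo-3-[(tert-butyldimethylsilyl)oxy]pent-4-en-1-yl}-5-hydroxy-2,2,6-trimethyloxan-3-yl]-3-methylpent-2-en-1-ol
Conditions: DIBAL-H (excess), CH2Cl2, −78 to −20 °C; Rochelle salt
Reagents that add atoms: none
Why: DIBAL-H reduces the tert-butyl enoate to the allylic alcohol (1,2-reduction of an ester) and cleaves the C3 acetate in the same operation, while the bromoalkene and the silyl ether are inert; the acetate is restored in step 15.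

**Step 13**
Reactants: 23 diol
Product: 24 (2E)-5-[(3R,5R,6S)-6-{(3R)-4-bromo-3-[(tert-butyldimethylsilyl)oxy]pent-4-en-1-yl}-5-hydroxy-2,2,6-trimethyloxan-3-yl]-3-methylpent-2-enal
Conditions: MnO2, CH2Cl2, rt
Reagents that add atoms: none
Why: Manganese dioxide oxidises only the allylic alcohol, leaves the saturated hindered C3 hydroxyl alone and keeps the 11E geometry.

**Step 14**
Reactants: 24 enal; 25 methyltriphenylphosphonium bromide
Product: 26 (2S,3R,5R)-2-{(3R)-4-bromo-3-[(tert-butyldimethylsilyl)oxy]pent-4-en-1-yl}-2,6,6-trimethyl-5-[(3E)-3-methylhexa-3,5-dien-1-yl]oxan-3-ol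
Conditions: 25, KHMDS, THF, 0 °C; then 24, −78 to 0 °C (excess ylide)
Reagents that add atoms: 25 methyltriphenylphosphonium bromide, C[P+](c1ccccc1)(c1ccccc1)c1ccccc1.[Br-]
Why: Wittig methylenation of the enal installs C9 and completes the terminal 1,3-diene without disturbing the 11E bond, the excess ylide covering the free C3 hydroxyl.

**Step 15**
Reactants: 26 dienol; 15 acetic anhydride
Product: 27 (2S,3R,5R)-2-{(3R)-4-bromo-3-[(tert-butyldimethylsilyl)oxy]pent-4-en-1-yl}-2,6,6-trimethyl-5-[(3E)-3-methylhexa-3,5-dien-1-yl]oxan-3-yl acetate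
Conditions: DMAP, Et3N, CH2Cl2, rt
Reagents that add atoms: 15 acetic anhydride, CC(=O)OC(C)=O
Why: DMAP-catalysed acetylation of the single free hydroxyl (C3) puts the acetate of the target in place.

**Step 16**
Reactants: 27 seco bromoalkene diene
Product: 29 (1R,3R,4S,7R,11E)-3-acetoxy-7-[(tert-butyldimethylsilyl)oxy]-4,15-epoxycembra-8(19),11-diene, via B-alkyl-9-BBN borane 28 (not isolated)
Conditions: 9-BBN, THF, 0 °C to rt; then slow addition to Pd(dppf)Cl2, AsPh3, Cs2CO3, degassed DMF/THF/H2O, rt (ca. 2 mM)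
Reagents that add atoms: none
Why: 9-BBN adds across the monosubstituted C9=C10 terminus of the diene with boron on C9 (anti-Markovnikov hydroboration) and aqueous carbonate converts the B-alkyl-9-BBN into its borate; Pd(0) inserts into the C8–Br bond, the primary alkyl group passes from boron to palladium, and reductive elimination forms C8–C9. The closest known reaction type is the hydroboration/intramolecular B-alkyl Suzuki–Miyaura macrocyclisation of ω-alkenyl vinyl halides. The 14-membered carbocycle is closed end to end as a macrocyclisation at the sp2(C8)–sp3(C9) bond, under high dilution by slow addition of the borane, and the cis arrangement of the two arms on the oxane brings the ends together. No stereocentre is formed: C7 was fixed in step 10 and lies on the far side of C8 from the new bond, and the 11E alkene is not involved. The selectivity needed is in the hydroboration, and it is secured because 9-BBN prefers the unhindered monosubstituted alkene over the trisubstituted C11=C12 bond and over the 2-bromoalkene, which is 1,1-disubstituted, shielded by the silyloxy group and deactivated by bromine. The acetate should tolerate aqueous Cs2CO3 at room temperature.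

**Step 17**
Reactants: 29 macrocyclic silyl ether
Product: 30 (1R,3R,4S,7R,11E)-4,15-epoxycembra-8(19),11-diene-3,7-diol 3-acetate (CNP0202897.1)
Conditions: HF·pyridine, THF/pyridine, 0 °C to rt
Reagents that add atoms: none
Why: Fluoride-mediated desilylation under buffered conditions frees the C7 hydroxyl while the acetate, the exocyclic methylene and the trisubstituted alkene stay untouched.

**Compound list**
1 | (+)-limonene 1,2-oxide, (4R)-1-methyl-4-(prop-1-en-2-yl)-7-oxabicyclo[4.1.0]heptane, cis/trans mixture | CC12OC1C[C@@H](CC2)C(C)=C | starting material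
2 | (4R)-limonene-1,2-diol | CC1(O)C(O)C[C@@H](CC1)C(C)=C | intermediate
3 | (3R)-6-oxo-3-(prop-1-en-2-yl)heptanal | O=CC[C@@H](CCC(C)=O)C(C)=C | intermediate
4 | 2-bromopropene | CC(Br)=C | starting material
5 | (5R)-7-hydroxy-8-methyl-5-(prop-1-en-2-yl)non-8-en-2-one, C7 epimers | C=C(C)C(O)C[C@@H](CCC(C)=O)C(C)=C | intermediate
6 | triethyl orthoacetate | CC(OCC)(OCC)OCC | starting material
7 | 1-ethoxyvinyl ether of 5 (mixed ketene acetal) | C=C(OCC)OC(C(C)=C)C[C@@H](CCC(C)=O)C(C)=C | intermediate
8 | ethyl (4E,7R)-4-methyl-10-oxo-7-(prop-1-en-2-yl)undec-4-enoate | CCOC(=O)CC/C(C)=C/C[C@@H](CCC(C)=O)C(C)=C | intermediate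
9 | tert-butyl diethylphosphonoacetate | CCOP(=O)(CC(=O)OC(C)(C)C)OCC | starting material
10 | 1-tert-butyl 12-ethyl (2E,6R,8E)-3,9-dimethyl-6-(prop-1-en-2-yl)dodeca-2,8-dienedioate | CCOC(=O)CC/C(C)=C/C[C@@H](CC/C(C)=C/C(=O)OC(C)(C)C)C(C)=C | intermediate
11 | tert-butyl (2E,6R)-7-[(2R,3R)-3-(3-ethoxy-3-oxopropyl)-3-methyloxiran-2-yl]-3-methyl-6-(prop-1-en-2-yl)hept-2-enoate, the (3R,4R)-epoxide | CCOC(=O)CC[C@@]1(C)O[C@@H]1C[C@@H](CC/C(C)=C/C(=O)OC(C)(C)C)C(C)=C | intermediate
12 | tert-butyl (2E,6R,8R)-8-hydroxy-3-methyl-8-[(2S)-2-methyl-5-oxooxolan-2-yl]-6-(prop-1-en-2-yl)oct-2-enoate | O=C1CC[C@](C)(O1)[C@H](O)C[C@@H](CC/C(C)=C/C(=O)OC(C)(C)C)C(C)=C | intermediate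
13 | N,O-dimethylhydroxylamine hydrochloride | CNOC.Cl | starting material
14 | tert-butyl (2E,6R,8R,9S)-8,9-dihydroxy-12-[methoxy(methyl)amino]-3,9-dimethyl-12-oxo-6-(prop-1-en-2-yl)dodec-2-enoate | CON(C)C(=O)CC[C@](C)(O)[C@H](O)C[C@@H](CC/C(C)=C/C(=O)OC(C)(C)C)C(C)=C | intermediate
15 | acetic anhydride | CC(=O)OC(C)=O | starting material
16 | tert-butyl (2E,6R,8R,9S)-8-acetoxy-9-hydroxy-12-[methoxy(methyl)amino]-3,9-dimethyl-12-oxo-6-(prop-1-en-2-yl)dodec-2-enoate | CON(C)C(=O)CC[C@](C)(O)[C@H](OC(C)=O)C[C@@H](CC/C(C)=C/C(=O)OC(C)(C)C)C(C)=C | intermediate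
17 | tert-butyl (2E)-5-[(3R,5R,6S)-5-acetoxy-6-{3-[methoxy(methyl)amino]-3-oxopropyl}-2,2,6-trimethyloxan-3-yl]-3-methylpent-2-enoate | CC(C)(C)OC(=O)/C=C(\C)CC[C@@H]1C[C@@H](OC(C)=O)[C@](C)(CCC(=O)N(C)OC)OC1(C)C | intermediate
18 | 1,1-dibromoethene | C=C(Br)Br | starting material
19 | tert-butyl (2E)-5-[(3R,5R,6S)-5-acetoxy-6-(4-bromo-3-oxopent-4-en-1-yl)-2,2,6-trimethyloxan-3-yl]-3-methylpent-2-enoate | CC(C)(C)OC(=O)/C=C(\C)CC[C@@H]1C[C@@H](OC(C)=O)[C@](C)(CCC(=O)C(Br)=C)OC1(C)C | intermediate
20 | tert-butyl (2E)-5-[(3R,5R,6S)-5-acetoxy-6-[(3R)-4-bromo-3-hydroxypent-4-en-1-yl]-2,2,6-trimethyloxan-3-yl]-3-methylpent-2-enoate | CC(C)(C)OC(=O)/C=C(\C)CC[C@@H]1C[C@@H](OC(C)=O)[C@](C)(CC[C@@H](O)C(Br)=C)OC1(C)C | intermediate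
21 | tert-butyldimethylsilyl trifluoromethanesulfonate | CC(C)(C)[Si](C)(C)OS(=O)(=O)C(F)(F)F | starting material
22 | tert-butyl (2E)-5-[(3R,5R,6S)-5-acetoxy-6-{(3R)-4-bromo-3-[(tert-butyldimethylsilyl)oxy]pent-4-en-1-yl}-2,2,6-trimethyloxan-3-yl]-3-methylpent-2-enoate | CC(C)(C)OC(=O)/C=C(\C)CC[C@@H]1C[C@@H](OC(C)=O)[C@](C)(CC[C@@H](O[Si](C)(C)C(C)(C)C)C(Br)=C)OC1(C)C | intermediate
23 | (2E)-5-[(3R,5R,6S)-6-{(3R)-4-bromo-3-[(tert-butyldimethylsilyl)oxy]pent-4-en-1-yl}-5-hydroxy-2,2,6-trimethyloxan-3-yl]-3-methylpent-2-en-1-ol | OC/C=C(\C)CC[C@@H]1C[C@@H](O)[C@](C)(CC[C@@H](O[Si](C)(C)C(C)(C)C)C(Br)=C)OC1(C)C | intermediate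
24 | (2E)-5-[(3R,5R,6S)-6-{(3R)-4-bromo-3-[(tert-butyldimethylsilyl)oxy]pent-4-en-1-yl}-5-hydroxy-2,2,6-trimethyloxan-3-yl]-3-methylpent-2-enal | O=C/C=C(\C)CC[C@@H]1C[C@@H](O)[C@](C)(CC[C@@H](O[Si](C)(C)C(C)(C)C)C(Br)=C)OC1(C)C | intermediate
25 | methyltriphenylphosphonium bromide | C[P+](c1ccccc1)(c1ccccc1)c1ccccc1.[Br-] | starting material
26 | (2S,3R,5R)-2-{(3R)-4-bromo-3-[(tert-butyldimethylsilyl)oxy]pent-4-en-1-yl}-2,6,6-trimethyl-5-[(3E)-3-methylhexa-3,5-dien-1-yl]oxan-3-ol | C=C/C=C(\C)CC[C@@H]1C[C@@H](O)[C@](C)(CC[C@@H](O[Si](C)(C)C(C)(C)C)C(Br)=C)OC1(C)C | intermediate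
27 | (2S,3R,5R)-2-{(3R)-4-bromo-3-[(tert-butyldimethylsilyl)oxy]pent-4-en-1-yl}-2,6,6-trimethyl-5-[(3E)-3-methylhexa-3,5-dien-1-yl]oxan-3-yl acetate (seco bromoalkene diene) | C=C/C=C(\C)CC[C@@H]1C[C@@H](OC(C)=O)[C@](C)(CC[C@@H](O[Si](C)(C)C(C)(C)C)C(Br)=C)OC1(C)C | intermediate
28 | (2S,3R,5R)-5-[(3E)-6-(9-borabicyclo[3.3.1]nonan-9-yl)-3-methylhex-3-en-1-yl]-2-{(3R)-4-bromo-3-[(tert-butyldimethylsilyl)oxy]pent-4-en-1-yl}-2,6,6-trimethyloxan-3-yl acetate | B1(C2CCCC1CCC2)CC/C=C(\C)CC[C@@H]3C[C@@H](OC(C)=O)[C@](C)(CC[C@@H](O[Si](C)(C)C(C)(C)C)C(Br)=C)OC3(C)C | intermediate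
29 | (1R,3R,4S,7R,11E)-3-acetoxy-7-[(tert-butyldimethylsilyl)oxy]-4,15-epoxycembra-8(19),11-diene | C=C1CC/C=C(\C)CC[C@@H]2C[C@@H](OC(C)=O)[C@](C)(CC[C@H]1O[Si](C)(C)C(C)(C)C)OC2(C)C | intermediate
30 | (1R,3R,4S,7R,11E)-4,15-epoxycembra-8(19),11-diene-3,7-diol 3-acetate (CNP0202897.1) | C=C1CC/C=C(\C)CC[C@@H]2C[C@@H](OC(C)=O)[C@](C)(CC[C@H]1O)OC2(C)C | target

**Step count**
Total: 17 steps. Longest linear sequence: 17 steps, from 1 to 30.

**Steps most likely to fail**

Step 16 (macrocyclisation). Transfer of the alkyl group from the borate to the alkenylpalladium bromide has to occur within a large, strained palladacycle, so protodeboronation, β-hydride elimination and intermolecular coupling may outrun ring closure. The fallback keeps the C8–C9 disconnection but replaces boron by zinc, which transmetallates without base or water. It sets out from 27: hydroboration with 9-BBN and oxidation with NaBO3·4H2O give the primary C9 alcohol F1, and Appel iodination (I2, PPh3, imidazole) gives the primary iodide F2. Zinc insertion (Zn dust, LiCl, THF, 40 °C; the alkenyl bromide is inert) gives the alkylzinc iodide F3, which is cyclised under high dilution by an intramolecular Negishi coupling (Pd2(dba)3/SPhos, THF/NMP). The route is rejoined at 29.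

Step 8 (oxane closure). The tertiary C15 cation equivalent may be lost by elimination back to alkene isomers or by capture of adventitious water before the hindered tertiary C4 hydroxyl attacks, and the hydroxy amide may relactonise while waiting. The fallback replaces the hydrogen-atom-transfer manifold by an electrophile-driven closure followed by radical reduction. It sets out from 16: iodoetherification (NIS, NaHCO3, MeCN, 0 °C) closes the same O–C15 bond by 6-exo attack of O4 on the iodonium ion and gives the iodomethyl oxane F4 (both C15 epimers). Radical deiodination (Bu3SnH, AIBN, toluene, 80 °C) removes the iodine together with the extra stereocentre. The route is rejoined at 17.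

Step 9 (carbenoid acylation). 1-Bromo-1-lithioethene may decompose by α-elimination before it is acylated, or attack the acetate competitively. The fallback separates acylation from halogenation. It sets out from 17: vinylmagnesium bromide (THF, −78 to −20 °C) gives the vinyl ketone F5. Bromine (CH2Cl2, −78 °C) adds to the unhindered enone to give the dibromo ketone F6, and triethylamine then eliminates hydrogen bromide in the same flask. The route is rejoined at 19.

**Further compounds**
F1 | step 16 | (2S,3R,5R)-2-{(3R)-4-bromo-3-[(tert-butyldimethylsilyl)oxy]pent-4-en-1-yl}-5-[(3E)-6-hydroxy-3-methylhex-3-en-1-yl]-2,6,6-trimethyloxan-3-yl acetate | OCC/C=C(\C)CC[C@@H]1C[C@@H](OC(C)=O)[C@](C)(CC[C@@H](O[Si](C)(C)C(C)(C)C)C(Br)=C)OC1(C)C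
F2 | step 16 | (2S,3R,5R)-2-{(3R)-4-bromo-3-[(tert-butyldimethylsilyl)oxy]pent-4-en-1-yl}-5-[(3E)-6-iodo-3-methylhex-3-en-1-yl]-2,6,6-trimethyloxan-3-yl acetate | ICC/C=C(\C)CC[C@@H]1C[C@@H](OC(C)=O)[C@](C)(CC[C@@H](O[Si](C)(C)C(C)(C)C)C(Br)=C)OC1(C)C
F3 | step 16 | alkylzinc iodide from F2 (iodozincio group on C9) | I[Zn]CC/C=C(\C)CC[C@@H]1C[C@@H](OC(C)=O)[C@](C)(CC[C@@H](O[Si](C)(C)C(C)(C)C)C(Br)=C)OC1(C)C
F4 | step 8 | tert-butyl (2E)-5-[(3R,5R,6S)-5-acetoxy-2-(iodomethyl)-6-{3-[methoxy(methyl)amino]-3-oxopropyl}-2,6-dimethyloxan-3-yl]-3-methylpent-2-enoate, C15 epimers | CC(C)(C)OC(=O)/C=C(\C)CC[C@@H]1C[C@@H](OC(C)=O)[C@](C)(CCC(=O)N(C)OC)OC1(C)CI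
F5 | step 9 | tert-butyl (2E)-5-[(3R,5R,6S)-5-acetoxy-2,2,6-trimethyl-6-(3-oxopent-4-en-1-yl)oxan-3-yl]-3-methylpent-2-enoate | CC(C)(C)OC(=O)/C=C(\C)CC[C@@H]1C[C@@H](OC(C)=O)[C@](C)(CCC(=O)C=C)OC1(C)C
F6 | step 9 | tert-butyl (2E)-5-[(3R,5R,6S)-5-acetoxy-6-(4,5-dibromo-3-oxopentyl)-2,2,6-trimethyloxan-3-yl]-3-methylpent-2-enoate | CC(C)(C)OC(=O)/C=C(\C)CC[C@@H]1C[C@@H](OC(C)=O)[C@](C)(CCC(=O)C(Br)CBr)OC1(C)C
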